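**A direct plan and its weak points**

A direct plan would start from the arene: 2',4'-dihydroxy-6'-methoxyacetophenone A1 would be diprenylated at C3 with dearomatisation to the acyl dienone A2, the acetyl group of A2 would be condensed with an aromatic aldehyde to the cinnamoyl dienone A3, and A3 would be closed to the target by an enantioselective oxa-Michael addition of the ring enol.
- The dearomative double C-prenylation would be weak: a phenolate dianion offers O-, C3- and C5-alkylation and mono-, di- and tri-alkylation side by side, so the quaternary carbon is made in the least selective reaction.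
- The condensation in concentrated aqueous base would be weak: the substrate is a vinylogous acid with a vinylogous methyl ester and a retro-Claisen-prone acyl group, and it must survive long exposure to hydroxide.
- The oxa-Michael closure would be weak: the only stereocentre is set last by a reversible C–O bond formation with a non-aromatic enol nucleophile, so retro-Michael opening erodes the configuration during the reaction and on isolation.

**Retrosynthetic overview of the new route**

- Feature used: ring A is a doubly vinylogous ester O1–C8a=C4a–C5(OMe)=C6–C7(=O) closed by the gem-diprenyl carbon C8; C8 with C7 and C8a is the α-carbon of a dialkylated acetoacetate, and C2 is a benzylic carbinol carbon.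
- Disconnections: C6–C7 (intramolecular C-acylation of an enol ether, key step), C4a–C5 (Negishi coupling that brings C5, C6 and the OMe group together), O1–C8a (cyclodehydration), C4–C4a (Claisen-type acylation), C8–CH2 twice (enolate alkylation).
- Ring order: the dihydropyranone (ring C) is closed first from an acyclic hydroxy diketone; ring A is closed last, on a monocyclic precursor, with no arene and no dearomatisation.
- How the weak steps are avoided: C8 is made by ordinary β-keto ester alkylation; C2 comes from a chiral-pool carbinol whose C–O bond is never made or broken; the OMe position is fixed by the carbon skeleton and not by a selective O-methylation; no aqueous hydroxide is used at any stage.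

Key step: step 6

Remark: locants (O1, C2 to C8a) are those of the chromene skeleton of the target; the carbinol carbon of the hydroxy ester becomes C2 with no bond to it made or broken, so the (S)-ester should give the (2S)-product.

**Route**

Step 1
Reactants: 1 prop-2-en-1-yl 3-oxobutanoate (allyl acetoacetate); 2 1-bromo-3-methylbut-2-ene (prenyl bromide)
Product: 3 prop-2-en-1-yl 2-acetyl-5-methyl-2-(3-methylbut-2-en-1-yl)hex-4-enoate
Conditions: NaH (1.1 equiv), 2 (1.1 equiv), THF, 0 °C to rt; then NaH (1.2 equiv), 2 (1.3 equiv), THF/DMF, 0 °C to rt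
Reagents that add atoms: prenyl bromide 2, CC(C)=CCBr
Why: Twofold C-alkylation of a β-keto ester enolate (acetoacetic ester alkylation) with a soft allylic bromide should build the quaternary carbon C8 with C7 (ester) and C8a (ketone) already attached; no stereocentre is formed.

Step 2
Reactants: 4 ethyl (3S)-3-hydroxy-3-phenylpropanoate; 5 N,O-dimethylhydroxylamine hydrochloride
Product: 6 (3S)-3-hydroxy-N-methoxy-N-methyl-3-phenylpropanamide
Conditions: 5 (2.5 equiv), i-PrMgCl (5.2 equiv), THF, −20 to 0 °C; aq. NH4Cl
Reagents that add atoms: N,O-dimethylhydroxylamine hydrochloride 5, CNOC.Cl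
Why: Aminolysis of the ester by the magnesium amide of 5 (Weinreb amide formation) should proceed with the carbinol held as its magnesium alkoxide, so the S configuration is carried over unchanged.

Step 3
Reactants: 3 prop-2-en-1-yl 2-acetyl-5-methyl-2-(3-methylbut-2-en-1-yl)hex-4-enoate; 6 (3S)-3-hydroxy-N-methoxy-N-methyl-3-phenylpropanamide
Product: 8 prop-2-en-1-yl 5-methyl-2-(3-methylbut-2-en-1-yl)-2-[(2S)-4-oxo-2-phenyl-3,4-dihydro-2H-pyran-6-yl]hex-4-enoate, via hydroxy diketone 7 (not isolated)
Conditions: 3 (1.6 equiv), LDA (1.6 equiv), THF, −78 °C; 6 as its magnesium alkoxide (i-PrMgCl, 1.05 equiv), −78 to −20 °C; AcOH, −78 °C; then TsOH·H2O (0.1 equiv), CH2Cl2, 0 °C to rt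
Reagents that add atoms: Weinreb amide 6, CON(C)C(=O)C[C@H](O)c1ccccc1
Why: Claisen-type C-acylation of the methyl-ketone enolate of 3 (its only enolisable position) by the Weinreb amide, followed by acid-catalysed cyclodehydration of the δ-hydroxy-β-diketone, should give the 2,3-dihydro-4H-pyran-4-one; O1 can reach only C8a in a six-membered ring, water can be lost only towards C4a because C8 is quaternary, and C2 keeps its S configuration.

Step 4
Reactants: 8 prop-2-en-1-yl 5-methyl-2-(3-methylbut-2-en-1-yl)-2-[(2S)-4-oxo-2-phenyl-3,4-dihydro-2H-pyran-6-yl]hex-4-enoate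
Product: 9 prop-2-en-1-yl 2-[(2S)-5-iodo-4-oxo-2-phenyl-3,4-dihydro-2H-pyran-6-yl]-5-methyl-2-(3-methylbut-2-en-1-yl)hex-4-enoate
Conditions: I2 (1.5 equiv), pyridine/CH2Cl2 (1:1), 0 °C to rt, dark; aq. Na2S2O3
Reagents that add atoms: iodine, II
Why: Electrophilic α-iodination of a vinylogous ester at its only nucleophilic vinylic carbon, C4a, should be irreversible through loss of the proton to pyridine, whereas the prenyl double bonds only form iodonium complexes reversibly in this nucleophile-free medium.

Step 5
Reactants: 9 prop-2-en-1-yl 2-[(2S)-5-iodo-4-oxo-2-phenyl-3,4-dihydro-2H-pyran-6-yl]-5-methyl-2-(3-methylbut-2-en-1-yl)hex-4-enoate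
Product: 11 2-[(2S)-5-(1-methoxyethenyl)-4-oxo-2-phenyl-3,4-dihydro-2H-pyran-6-yl]-5-methyl-2-(3-methylbut-2-en-1-yl)hex-4-enoic acid, via allyl ester 10 (not isolated)
Conditions: (1-methoxyethenyl)zinc chloride (3 equiv; from methyl vinyl ether, t-BuLi, THF, −78 to 0 °C, then ZnCl2), Pd(PPh3)4 (5 mol %), THF, 0 °C to rt; MeOH; then sodium p-toluenesulfinate (1.5 equiv), rt; pH 6 phosphate buffer, 0 °C; the acid is extracted into CH2Cl2 containing 2,6-lutidine, kept cold and used at once
Reagents that add atoms: (1-methoxyethenyl)zinc chloride, COC(=C)[Zn]Cl (made in the flask from methyl vinyl ether, COC=C)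
Why: Negishi coupling of the α-iodo enone with an α-alkoxyvinylzinc reagent should form C4a–C5 and bring in C6 and the methoxy group (transmetalation at rt should outrun carbopalladation of the prenyl groups); the same zerovalent palladium catalyst then ionises the allyl ester and the sulfinate traps the π-allyl complex (Tsuji–Trost deallylation) under neutral conditions that spare the acid-labile 2-methoxydiene.

Step 6
Reactants: 11 2-[(2S)-5-(1-methoxyethenyl)-4-oxo-2-phenyl-3,4-dihydro-2H-pyran-6-yl]-5-methyl-2-(3-methylbut-2-en-1-yl)hex-4-enoic acid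
Product: 13 griffinone A, (2S)-5-methoxy-8,8-bis(3-methylbut-2-en-1-yl)-2-phenyl-2,3-dihydro-4H-chromene-4,7(8H)-dione, via acid chloride 12 (not isolated)
Conditions: 1-chloro-N,N,2-trimethylprop-1-en-1-amine (1.1 equiv), 2,6-lutidine (3 equiv), CH2Cl2, 0 °C; then ClCH2CH2Cl, rt to 50 °C; Et3N-deactivated SiO2
Reagents that add atoms: none
Why: The acid is turned under neutral conditions into acid chloride 12; its acyl carbon C7 is attacked by C6, the terminal carbon of the 2-methoxydiene (an enol ether also pushed by O1 through C8a=C4a), and loss of the C6 proton from the methoxy-stabilised oxocarbenium ion to 2,6-lutidine gives the vinylogous ester C5(OMe)=C6–C7=O. The closest known reaction type is the Friedel–Crafts-type C-acylation of enol ethers by acid chlorides, here run intramolecularly. Ring A closes by the C6–C7 bond in a 6-(enolendo)-exo-trig mode, with both reacting arms held cis on the C4a=C8a double bond of ring C. No new stereocentre is formed, and C2 is safe because no base strong enough to enolise C3 and no acid able to ionise the benzylic C2–O1 bond is present. The step needs C-acylation at C6 only and no reaction at the prenyl groups: the methyl group blocks O-acylation, C4a is fully substituted, and the electrophile is a covalent acyl chloride without Lewis acid, so no acylium ion (and no decarbonylation at the quaternary carbon) should arise and the oxocarbenium ion is deprotonated at once. The methoxy group sits at C5 by construction.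

**Compound list**

1 | prop-2-en-1-yl 3-oxobutanoate (allyl acetoacetate) | CC(=O)CC(=O)OCC=C | starting material
2 | 1-bromo-3-methylbut-2-ene (prenyl bromide) | CC(C)=CCBr | starting material
3 | prop-2-en-1-yl 2-acetyl-5-methyl-2-(3-methylbut-2-en-1-yl)hex-4-enoate | CC(=O)C(CC=C(C)C)(CC=C(C)C)C(=O)OCC=C | intermediate
4 | ethyl (3S)-3-hydroxy-3-phenylpropanoate | CCOC(=O)C[C@H](O)c1ccccc1 | starting material
5 | N,O-dimethylhydroxylamine hydrochloride | CNOC.Cl | starting material
6 | (3S)-3-hydroxy-N-methoxy-N-methyl-3-phenylpropanamide | CON(C)C(=O)C[C@H](O)c1ccccc1 | intermediate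
7 | prop-2-en-1-yl 2-[(5S)-5-hydroxy-3-oxo-5-phenylpentanoyl]-5-methyl-2-(3-methylbut-2-en-1-yl)hex-4-enoate | C=CCOC(=O)C(CC=C(C)C)(CC=C(C)C)C(=O)CC(=O)C[C@H](O)c1ccccc1 | intermediate
8 | prop-2-en-1-yl 5-methyl-2-(3-methylbut-2-en-1-yl)-2-[(2S)-4-oxo-2-phenyl-3,4-dihydro-2H-pyran-6-yl]hex-4-enoate | C=CCOC(=O)C(CC=C(C)C)(CC=C(C)C)C1=CC(=O)C[C@@H](c2ccccc2)O1 | intermediate
9 | prop-2-en-1-yl 2-[(2S)-5-iodo-4-oxo-2-phenyl-3,4-dihydro-2H-pyran-6-yl]-5-methyl-2-(3-methylbut-2-en-1-yl)hex-4-enoate | C=CCOC(=O)C(CC=C(C)C)(CC=C(C)C)C1=C(I)C(=O)C[C@@H](c2ccccc2)O1 | intermediate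
10 | prop-2-en-1-yl 2-[(2S)-5-(1-methoxyethenyl)-4-oxo-2-phenyl-3,4-dihydro-2H-pyran-6-yl]-5-methyl-2-(3-methylbut-2-en-1-yl)hex-4-enoate | C=CCOC(=O)C(CC=C(C)C)(CC=C(C)C)C1=C(C(=C)OC)C(=O)C[C@@H](c2ccccc2)O1 | intermediate
11 | 2-[(2S)-5-(1-methoxyethenyl)-4-oxo-2-phenyl-3,4-dihydro-2H-pyran-6-yl]-5-methyl-2-(3-methylbut-2-en-1-yl)hex-4-enoic acid | OC(=O)C(CC=C(C)C)(CC=C(C)C)C1=C(C(=C)OC)C(=O)C[C@@H](c2ccccc2)O1 | intermediate
12 | 2-[(2S)-5-(1-methoxyethenyl)-4-oxo-2-phenyl-3,4-dihydro-2H-pyran-6-yl]-5-methyl-2-(3-methylbut-2-en-1-yl)hex-4-enoyl chloride | ClC(=O)C(CC=C(C)C)(CC=C(C)C)C1=C(C(=C)OC)C(=O)C[C@@H](c2ccccc2)O1 | intermediate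
13 | griffinone A, (2S)-5-methoxy-8,8-bis(3-methylbut-2-en-1-yl)-2-phenyl-2,3-dihydro-4H-chromene-4,7(8H)-dione | COC1=CC(=O)C(CC=C(C)C)(CC=C(C)C)C2=C1C(=O)C[C@@H](c1ccccc1)O2 | target

**Step count and risks**

Total step count: 6. Longest linear sequence: 5 (steps 1, 3, 4, 5, 6).

Steps most likely to fail:

1. Step 6 (closure of ring A). The acid-labile 2-methoxydiene may be protonated or acylated while the carboxyl group is activated, attack on the hindered acyl chloride may be slow, or the vinylogous β-keto acid may lose CO2 before activation. The fallback reverses the order in which the two bonds of ring A are made and sets out from iodide 9. Ruthenium-catalysed deallylation ([CpRu(MeCN)3]PF6, quinaldic acid, MeOH), which leaves the C–I bond alone, would give the iodo acid F1. The same chloroenamine would convert it into the iodo acid chloride F2, which would C-acylate 1,1-dimethoxyethene (Et3N, CH2Cl2) to the acyl ketene acetal F3. Iodine–magnesium exchange (i-PrMgCl·LiCl, THF, −40 °C) would then make C4a a carbanion that adds to the acetal carbon C5 and expels methoxide (addition–elimination). This closes ring A by the C4a–C5 bond and comes back to the route at 13.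

2. Step 3 (acylation and closure of ring C). The neighbouring alkoxide may fragment the α,α-disubstituted β-keto ester by retro-Claisen cleavage, acylation by the amide may stay incomplete, or the acid may dehydrate the benzylic carbinol. The fallback builds ring C from an ynone and sets out from 3 and 6. Ketone 3 would be converted in one flask through the enol phosphate F4 (LDA; ClP(O)(OEt)2; then LDA) into the terminal alkyne F5. Its lithium acetylide (LiHMDS, THF, −78 °C) would add to amide 6 to give the β-hydroxy ynone F6. A 6-endo-dig oxa-Michael addition (K2CO3, MeOH, 0 °C) would close the pyranone and come back to the route at 8.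

3. Step 4 (iodination at C4a). Iodonium chemistry at the two prenyl double bonds may compete, or substitution at the hindered vinylogous ester may be slow. The fallback iodinates before ring C exists and sets out from the crude hydroxy diketone 7. Its enol, far more nucleophilic than a trisubstituted alkene, would take iodine from N-iodosuccinimide (CH2Cl2, 0 °C) to give the iodo diketone F7 as a mixture at the iodinated carbon. Cyclodehydration (TsOH·H2O, CH2Cl2) would then come back to the route at 9.

Further compounds
F1 | step 6 | 2-[(2S)-5-iodo-4-oxo-2-phenyl-3,4-dihydro-2H-pyran-6-yl]-5-methyl-2-(3-methylbut-2-en-1-yl)hex-4-enoic acid | OC(=O)C(CC=C(C)C)(CC=C(C)C)C1=C(I)C(=O)C[C@@H](c2ccccc2)O1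
F2 | step 6 | 2-[(2S)-5-iodo-4-oxo-2-phenyl-3,4-dihydro-2H-pyran-6-yl]-5-methyl-2-(3-methylbut-2-en-1-yl)hex-4-enoyl chloride | ClC(=O)C(CC=C(C)C)(CC=C(C)C)C1=C(I)C(=O)C[C@@H](c2ccccc2)O1
F3 | step 6 | (2S)-6-[1,1-dimethoxy-7-methyl-4-(3-methylbut-2-en-1-yl)-3-oxoocta-1,6-dien-4-yl]-5-iodo-2-phenyl-2,3-dihydro-4H-pyran-4-one | COC(OC)=CC(=O)C(CC=C(C)C)(CC=C(C)C)C1=C(I)C(=O)C[C@@H](c2ccccc2)O1
F4 | step 3 | prop-2-en-1-yl 2-{1-[(diethoxyphosphoryl)oxy]ethenyl}-5-methyl-2-(3-methylbut-2-en-1-yl)hex-4-enoate | C=CCOC(=O)C(CC=C(C)C)(CC=C(C)C)C(=C)OP(=O)(OCC)OCC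
F5 | step 3 | prop-2-en-1-yl 2-ethynyl-5-methyl-2-(3-methylbut-2-en-1-yl)hex-4-enoate | C=CCOC(=O)C(CC=C(C)C)(CC=C(C)C)C#C
F6 | step 3 | prop-2-en-1-yl 2-[(5S)-5-hydroxy-3-oxo-5-phenylpent-1-yn-1-yl]-5-methyl-2-(3-methylbut-2-en-1-yl)hex-4-enoate | C=CCOC(=O)C(CC=C(C)C)(CC=C(C)C)C#CC(=O)C[C@H](O)c1ccccc1
F7 | step 4 | prop-2-en-1-yl 2-[(5S)-5-hydroxy-2-iodo-3-oxo-5-phenylpentanoyl]-5-methyl-2-(3-methylbut-2-en-1-yl)hex-4-enoate | C=CCOC(=O)C(CC=C(C)C)(CC=C(C)C)C(=O)C(I)C(=O)C[C@H](O)c1ccccc1
A1 | direct plan | 1-(2,4-dihydroxy-6-methoxyphenyl)ethan-1-one | COc1cc(O)cc(O)c1C(C)=O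
A2 | direct plan | 4-acetyl-5-hydroxy-3-methoxy-6,6-bis(3-methylbut-2-en-1-yl)cyclohexa-2,4-dien-1-one | COC1=CC(=O)C(CC=C(C)C)(CC=C(C)C)C(O)=C1C(C)=O
A3 | direct plan | 5-hydroxy-3-methoxy-6,6-bis(3-methylbut-2-en-1-yl)-4-[(2E)-3-phenylprop-2-enoyl]cyclohexa-2,4-dien-1-one | COC1=CC(=O)C(CC=C(C)C)(CC=C(C)C)C(O)=C1C(=O)/C=C/c1ccccc1
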